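**Strategy**

The target is two (S)-herbertenediol units joined through a CH2 bridge, so both halves come from one monomer, (S)-herbertenediol dimethyl ether. In each 1,2,2-trimethylcyclopentyl ring the bond between the quaternary benzylic carbon C1 (aryl, methyl) and the ring CH2 C5 is disconnected, and the neighbouring gem-dimethyl carbon C2 is read as a former carbonyl. The key step, an enantioselective acid-catalysed protio-semipinacol ring expansion of an achiral 1-(1-arylvinyl)cyclobutanol, shifts a cyclobutane CH2 onto a benzylic cation and so creates, in one operation, the C1–C5 bond, the five-membered ring, the C1 stereocentre and the C2 ketone. Methylenation, cyclopropanation and hydrogenolysis install the gem-dimethyl group; benzylic oxidation, aryllithium addition, deoxygenation and demethylation join the halves.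

Key step: step 4

Remark on the chemistry: both cyclopentyl stereocentres of the target are (S) by CIP analysis. The same spatial arrangement is (R) in ketone 9 only because the carbonyl carbon outranks the aryl group. The four phenols are carried as methyl ethers until the last step.

**Route**

Step 1
Reactants: 1 3,4-dimethoxytoluene; 2 N-methoxy-N-methylacetamide
Product: 4 1-(2,3-dimethoxy-5-methylphenyl)ethan-1-one, via aryllithium 3 (not isolated)
Conditions: n-BuLi, TMEDA, Et2O, 0 °C to rt; then 2, −78 to 0 °C; aq. NH4Cl
Reagents that add atoms: none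
Why: Directed ortho-metalation followed by ketone synthesis from an N-methoxy-N-methyl amide: the methoxy groups should direct lithiation to the less hindered ortho position (C5 of 1, not C2 between methyl and methoxy), and the chelated tetrahedral adduct prevents a second addition.

Step 2
Reactants: 4 1-(2,3-dimethoxy-5-methylphenyl)ethan-1-one
Product: 5 N'-[(1E)-1-(2,3-dimethoxy-5-methylphenyl)ethylidene]-2,4,6-triisopropylbenzenesulfonohydrazide
Conditions: 2,4,6-triisopropylbenzenesulfonohydrazide, cat. HCl, MeOH, rt
Reagents that add atoms: 2,4,6-triisopropylbenzenesulfonohydrazide CC(C)c1cc(C(C)C)c(S(=O)(=O)NN)c(C(C)C)c1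
Why: Acid-catalysed hydrazone condensation; the E isomer (aryl anti to the sulfonamide nitrogen) should predominate and places the methyl group syn to the N–N bond as the next step requires, while the triisopropylphenyl group suppresses ortho-lithiation of the sulfonyl arene.

Step 3
Reactants: 5 the E-hydrazone; 6 cyclobutanone
Product: 8 1-[1-(2,3-dimethoxy-5-methylphenyl)ethenyl]cyclobutan-1-ol, via vinyllithium 7 (not isolated)
Conditions: n-BuLi (2.1 equiv), THF, −78 to 0 °C; then 6, −78 °C; aq. NH4Cl
Reagents that add atoms: none
Why: Shapiro reaction followed by 1,2-addition: double deprotonation (N–H, then the methyl group, the only α-C–H bonds), loss of sulfinate and N2 give the 1-arylvinyllithium regiospecifically, which adds to the strained and therefore highly electrophilic carbonyl of cyclobutanone.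

Step 4
Reactants: 8 1-[1-(2,3-dimethoxy-5-methylphenyl)ethenyl]cyclobutan-1-ol
Product: 9 (R)-2-(2,3-dimethoxy-5-methylphenyl)-2-methylcyclopentan-1-one
Conditions: 3,3'-bis(2,4,6-triisopropylphenyl)-1,1'-binaphthyl-2,2'-diyl N-triflylphosphoramide (10 mol%, the enantiomer that delivers 9), PhMe, 4 Å MS, −20 °C to rt
Reagents that add atoms: none
Why: Proposed new method: the chiral acid protonates the terminal CH2 of the electron-rich 1,1-disubstituted styrene of 8 in the Markovnikov sense, giving a tertiary benzylic cation that stays paired with the phosphoramide anion, itself hydrogen-bonded to the cyclobutanol OH; one cyclobutane CH2 then migrates to the cationic carbon, about 20 kcal/mol of ring strain is released, and the resulting oxocarbenium ion returns its proton to the anion. The closest known reaction types are the enantioselective halonium-initiated ring expansion of 1-(1-arylvinyl)cyclobutanols and the chiral-acid-catalysed protio-semipinacol rearrangement of enol-ether-type allylic cyclobutanols and of vinylic cyclopropanols; the proton-initiated enantioselective version on a plain 1-arylvinylcyclobutanol is the extrapolation. The cyclopentanone ring is closed by a suprafacial 1,2-carbon (Wagner–Meerwein) shift, a four-to-five ring expansion in which the new C1–C5 bond forms as the carbinol–CH2 bond breaks, not by an end-to-end cyclization. The quaternary centre C1 is the only new stereocentre; it is set by the face of the planar cation that receives the migrating CH2 (the two ring CH2 groups are enantiotopic), and that face is chosen by the chiral counter-anion, so the catalyst antipode that gives (R)-9 is fixed in a first run. The step needs migration to outrun proton loss to a diene, ionization of the tertiary allylic alcohol and arene alkylation by the cation; the strained ring, the cation-stabilizing ortho-methoxy group, the non-nucleophilic solvent and the low temperature secure this.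

Step 5
Reactants: 9 (R)-2-(2,3-dimethoxy-5-methylphenyl)-2-methylcyclopentan-1-one
Product: 10 1,2-dimethoxy-5-methyl-3-[(1S)-1-methyl-2-methylidenecyclopentyl]benzene
Conditions: Ph3PCH3Br, KOtBu, PhMe, rt to 110 °C
Reagents that add atoms: methyltriphenylphosphonium bromide C[P+](c1ccccc1)(c1ccccc1)c1ccccc1.[Br-]
Why: Wittig methylenation, for which the ylide at elevated temperature should overcome the hindrance of the α-quaternary ketone; the quaternary stereocentre carries no hydrogen and cannot epimerize under base.

Step 6
Reactants: 10 1,2-dimethoxy-5-methyl-3-[(1S)-1-methyl-2-methylidenecyclopentyl]benzene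
Product: 11 (4S)-4-(2,3-dimethoxy-5-methylphenyl)-4-methylspiro[2.4]heptane
Conditions: Et2Zn, CH2I2, CH2Cl2, 0 °C to rt
Reagents that add atoms: diiodomethane ICI
Why: Simmons–Smith cyclopropanation of the 1,1-disubstituted alkene by the zinc carbenoid; the spiro carbon created is not stereogenic, so facial selectivity is immaterial.

Step 7
Reactants: 11 (4S)-4-(2,3-dimethoxy-5-methylphenyl)-4-methylspiro[2.4]heptane
Product: 12 1,2-dimethoxy-5-methyl-3-[(1S)-1,2,2-trimethylcyclopentyl]benzene
Conditions: H2 (3 atm), PtO2, AcOH, rt
Reagents that add atoms: none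
Why: Catalytic hydrogenolysis of the cyclopropane at its least hindered CH2–CH2 bond turns the spiro ring into the gem-dimethyl group without any cationic intermediate next to the quaternary stereocentre, so its configuration should be preserved.

Step 8
Reactants: 12 1,2-dimethoxy-5-methyl-3-[(1S)-1,2,2-trimethylcyclopentyl]benzene
Product: 13 3,4-dimethoxy-5-[(1S)-1,2,2-trimethylcyclopentyl]benzaldehyde
Conditions: (NH4)2Ce(NO3)6 (4.2 equiv), AcOH/H2O, 50 °C
Reagents that add atoms: water O
Why: Benzylic oxidation through the arene radical cation (single-electron transfer to tetravalent cerium): the only benzylic C–H bonds are those of the aryl methyl group, the ring positions para to the methoxy groups are substituted or blocked so biaryl coupling is shut down, and the aldehyde formed is deactivated toward further oxidation.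

Step 9
Reactants: 12 1,2-dimethoxy-5-methyl-3-[(1S)-1,2,2-trimethylcyclopentyl]benzene; 13 3,4-dimethoxy-5-[(1S)-1,2,2-trimethylcyclopentyl]benzaldehyde
Product: 15 {2,3-dimethoxy-6-methyl-4-[(1S)-1,2,2-trimethylcyclopentyl]phenyl}{3,4-dimethoxy-5-[(1S)-1,2,2-trimethylcyclopentyl]phenyl}methanol (both carbinol epimers), via aryllithium 14 (not isolated)
Conditions: 12 (1.3 equiv), n-BuLi (1.2 equiv), TMEDA, Et2O/hexane, 0 °C to rt; then 13 (1.0 equiv), −78 to 0 °C; aq. NH4Cl
Reagents that add atoms: none
Why: Directed ortho-metalation followed by 1,2-addition: the only hydrogen ortho to a methoxy group in 12 is H6 (between OMe and CH3), the situation in which 3,4,5-trimethoxytoluene is known to lithiate cleanly; the carbinol carbon forms as a mixture of epimers, which is irrelevant because it becomes CH2 in step 10.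

Step 10
Reactants: 15 the diarylmethanol
Product: 16 2-({3,4-dimethoxy-5-[(1S)-1,2,2-trimethylcyclopentyl]phenyl}methyl)-3,4-dimethoxy-1-methyl-5-[(1S)-1,2,2-trimethylcyclopentyl]benzene
Conditions: Et3SiH, CF3CO2H, CH2Cl2, 0 °C
Reagents that add atoms: none
Why: Ionic hydrogenation: the doubly benzylic, methoxy-stabilized cation formed in acid is captured by hydride from the silane, and nothing else in the molecule is reducible or acid-labile under these conditions.

Step 11
Reactants: 16 the tetramethyl ether
Product: 17 3-({3,4-dihydroxy-5-[(1S)-1,2,2-trimethylcyclopentyl]phenyl}methyl)-4-methyl-6-[(1S)-1,2,2-trimethylcyclopentyl]benzene-1,2-diol (CNP0137546.1)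
Conditions: BBr3 (8 equiv), CH2Cl2, −78 °C to rt; then degassed H2O, under argon
Reagents that add atoms: none
Why: Lewis-acid cleavage of the four aryl methyl ethers by BBr3; the hydrocarbon skeleton and the quaternary stereocentres are inert, and oxygen-free work-up protects the catechols.

**Compound list**

1 | 3,4-dimethoxytoluene | Cc1ccc(OC)c(OC)c1 | starting material
2 | N-methoxy-N-methylacetamide | CC(=O)N(C)OC | starting material
3 | (2,3-dimethoxy-5-methylphenyl)lithium | [Li]c1cc(C)cc(OC)c1OC | intermediate (not isolated)
4 | 1-(2,3-dimethoxy-5-methylphenyl)ethan-1-one | CC(=O)c1cc(C)cc(OC)c1OC | intermediate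
5 | N'-[(1E)-1-(2,3-dimethoxy-5-methylphenyl)ethylidene]-2,4,6-triisopropylbenzenesulfonohydrazide | C/C(=N\NS(=O)(=O)c1c(C(C)C)cc(C(C)C)cc1C(C)C)c1cc(C)cc(OC)c1OC | intermediate
6 | cyclobutanone | O=C1CCC1 | starting material
7 | [1-(2,3-dimethoxy-5-methylphenyl)ethenyl]lithium | [Li]C(=C)c1cc(C)cc(OC)c1OC | intermediate (not isolated)
8 | 1-[1-(2,3-dimethoxy-5-methylphenyl)ethenyl]cyclobutan-1-ol | C=C(c1cc(C)cc(OC)c1OC)C1(O)CCC1 | intermediate
9 | (R)-2-(2,3-dimethoxy-5-methylphenyl)-2-methylcyclopentan-1-one | COc1cc(C)cc([C@@]2(C)CCCC2=O)c1OC | intermediate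
10 | 1,2-dimethoxy-5-methyl-3-[(1S)-1-methyl-2-methylidenecyclopentyl]benzene | COc1cc(C)cc([C@@]2(C)CCCC2=C)c1OC | intermediate
11 | (4S)-4-(2,3-dimethoxy-5-methylphenyl)-4-methylspiro[2.4]heptane | COc1cc(C)cc([C@@]2(C)CCCC23CC3)c1OC | intermediate
12 | 1,2-dimethoxy-5-methyl-3-[(1S)-1,2,2-trimethylcyclopentyl]benzene ((S)-herbertenediol dimethyl ether) | COc1cc(C)cc([C@@]2(C)CCCC2(C)C)c1OC | intermediate
13 | 3,4-dimethoxy-5-[(1S)-1,2,2-trimethylcyclopentyl]benzaldehyde | COc1cc(C=O)cc([C@@]2(C)CCCC2(C)C)c1OC | intermediate
14 | {2,3-dimethoxy-6-methyl-4-[(1S)-1,2,2-trimethylcyclopentyl]phenyl}lithium | [Li]c1c(C)cc([C@@]2(C)CCCC2(C)C)c(OC)c1OC | intermediate (not isolated)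
15 | {2,3-dimethoxy-6-methyl-4-[(1S)-1,2,2-trimethylcyclopentyl]phenyl}{3,4-dimethoxy-5-[(1S)-1,2,2-trimethylcyclopentyl]phenyl}methanol (both carbinol epimers) | Cc1cc([C@@]2(C)CCCC2(C)C)c(OC)c(OC)c1C(O)c1cc(OC)c(OC)c([C@@]2(C)CCCC2(C)C)c1 | intermediate
16 | 2-({3,4-dimethoxy-5-[(1S)-1,2,2-trimethylcyclopentyl]phenyl}methyl)-3,4-dimethoxy-1-methyl-5-[(1S)-1,2,2-trimethylcyclopentyl]benzene | Cc1cc([C@@]2(C)CCCC2(C)C)c(OC)c(OC)c1Cc1cc(OC)c(OC)c([C@@]2(C)CCCC2(C)C)c1 | intermediate
17 | 3-({3,4-dihydroxy-5-[(1S)-1,2,2-trimethylcyclopentyl]phenyl}methyl)-4-methyl-6-[(1S)-1,2,2-trimethylcyclopentyl]benzene-1,2-diol | Cc1cc([C@@]2(C)CCCC2(C)C)c(O)c(O)c1Cc1cc(O)c(O)c([C@@]2(C)CCCC2(C)C)c1 | target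

**Step count and risks**

Total step count: 11. Longest linear sequence: 11 steps (steps 1 to 11; monomer 12 enters both step 8 and step 9).

Steps most likely to fail:

1. Step 4 (Proposed new method). The risk is poor face discrimination within the ion pair, or proton loss and ionization of the allylic alcohol competing with the 1,2-shift. The fallback sets out from 8 and returns at 9 with known chemistry that keeps the same ring expansion. The alkene of 8 is attacked by electrophilic chlorine from 1,3-dichloro-5,5-dimethylhydantoin under catalysis by (DHQD)2PHAL or its pseudo-enantiomer (DHQ)2PHAL, as the sense requires. This is a known enantioselective chlorination/ring expansion of 1-(1-arylvinyl)cyclobutanols and should give (S)-2-(chloromethyl)-2-(2,3-dimethoxy-5-methylphenyl)cyclopentan-1-one F1. The C–Cl bond is then reduced with Bu3SnH at high concentration (AIBN, PhH, 80 °C), so that hydrogen transfer outruns 1,2-aryl shift and ring enlargement of the primary radical, giving 9.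

2. Step 8. The risk is over-oxidation, ring nitration or C–C fragmentation of the arene radical cation instead of clean loss of a benzylic proton. The fallback sets out from 12 and returns at 16, bypassing 13 and 15. Wohl–Ziegler bromination of 12 (N-bromosuccinimide, light, PhCF3, reflux) should give 5-(bromomethyl)-1,2-dimethoxy-3-[(1S)-1,2,2-trimethylcyclopentyl]benzene F2. Aryllithium 14, made from a second portion of 12 as in step 9, is transmetalated with ZnCl2 to chloro{2,3-dimethoxy-6-methyl-4-[(1S)-1,2,2-trimethylcyclopentyl]phenyl}zinc F3. Negishi coupling of F2 with F3 under zerovalent palladium catalysis (Pd(OAc)2 with 2-dicyclohexylphosphino-2',6'-dimethoxybiphenyl, THF, rt to 50 °C) should give 16.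

3. Step 9. The risk is incomplete or misdirected lithiation (lateral deprotonation of the aryl methyl group) and addition of residual n-BuLi to the aldehyde. The fallback sets out from 12 and returns at 14. Electrophilic bromination of 12 (N-bromosuccinimide, MeCN, 0 °C) at the same ring position should give 2-bromo-3,4-dimethoxy-1-methyl-5-[(1S)-1,2,2-trimethylcyclopentyl]benzene F4. Bromine–lithium exchange with n-BuLi (THF, −78 °C) then gives 14 stoichiometrically and regiospecifically, and 13 is added as in step 9.

**Further compounds**

F1 | step 4 | (S)-2-(chloromethyl)-2-(2,3-dimethoxy-5-methylphenyl)cyclopentan-1-one | COc1cc(C)cc([C@@]2(CCl)CCCC2=O)c1OC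
F2 | step 8 | 5-(bromomethyl)-1,2-dimethoxy-3-[(1S)-1,2,2-trimethylcyclopentyl]benzene | COc1cc(CBr)cc([C@@]2(C)CCCC2(C)C)c1OC
F3 | step 8 | chloro{2,3-dimethoxy-6-methyl-4-[(1S)-1,2,2-trimethylcyclopentyl]phenyl}zinc | Cl[Zn]c1c(C)cc([C@@]2(C)CCCC2(C)C)c(OC)c1OC
F4 | step 9 | 2-bromo-3,4-dimethoxy-1-methyl-5-[(1S)-1,2,2-trimethylcyclopentyl]benzene | Cc1cc([C@@]2(C)CCCC2(C)C)c(OC)c(OC)c1Br
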